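**Retrosynthetic overview**
1. The enone and the C13–C14 bond are made last: the alkyllithium from sulfide 22 adds 1,2 to vinylogous ester 13, and acid transposes the carbonyl (Stork–Danheiser).
2. Left half (22): the oxepane C–O bond and the cyclohexane C–C bond are formed together from diepoxide 18 by an epoxonium cascade ended by an acyl-lactone enol ether. The lactone is then opened (PhSH, loss of CO2) to the two-carbon arm, and MeMgBr sets the axial carbinol.
3. Right half (13): Pauson–Khand reaction of (R)-dehydrolinalool 4 gives the two five-membered rings, OH-directed hydrogenation sets the ring fusion, and a ketene [2+2]/retro-aldol sequence enlarges the cyclopentanone to the seven-membered 1,3-dione.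
4. Both halves come from geraniol through one Sharpless epoxide (2), which supplies C5a/C9a on the left and C1 on the right. The C3 carbinol comes from a separate Shi epoxidation of opposite facial sense.
5. Ring order: left, oxepane and cyclohexane in one step; right, the two five-membered carbocycles first, then the seven-membered ring by enlargement.

Assumption: catalysts (the L-sorbose-derived enantiomer of the Shi ketone, [Ir(cod)(PCy3)(py)]PF6) and commodity reagents are bought, and a one-pot sequence whose intermediate is not purified counts as one step.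

**Route**

Step 1
Reactants: 1 geraniol
Product: 2 (2R,3R)-2,3-epoxygeraniol
Conditions: Ti(OiPr)4 (10 mol%), D-(−)-diisopropyl tartrate (12 mol%), t-BuOOH, 4 Å MS, CH2Cl2, −20 °C
Reagents that add atoms: tert-butyl hydroperoxide, CC(C)(C)OO
Why: Sharpless asymmetric epoxidation reacts only at the allylic alcohol, and the D-tartrate ligand sets the (2R,3R)-epoxide that later becomes C9a/C5a of the left half and C1 of the right half.

Step 2
Reactants: 2 (2R,3R)-2,3-epoxygeraniol
Product: 3 (2S,3R)-2-(chloromethyl)-3-methyl-3-(4-methylpent-3-en-1-yl)oxirane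
Conditions: PPh3, CCl4, NaHCO3 (cat.), reflux
Reagents that add atoms: carbon tetrachloride, ClC(Cl)(Cl)Cl
Why: Appel chlorination of the primary alcohol leaves the epoxide and its two stereocentres untouched.

Step 3
Reactants: 3 (2S,3R)-2-(chloromethyl)-3-methyl-3-(4-methylpent-3-en-1-yl)oxirane
Product: 4 (3R)-3,7-dimethyloct-6-en-1-yn-3-ol ((R)-dehydrolinalool)
Conditions: n-BuLi (3.2 equiv), THF, −40 °C; then H2O
Reagents that add atoms: none
Why: base-induced double elimination of a 2,3-epoxy chloride (epoxide opening to the chloro-allyl alkoxide, then loss of HCl) gives the terminal propargylic alcohol without breaking the C–O bond of the tertiary carbon, so (3R) is kept.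

Step 4
Reactants: 4 (3R)-3,7-dimethyloct-6-en-1-yn-3-ol
Product: 5 (8R)-8-hydroxy-4,4,8-trimethylbicyclo[3.3.0]oct-1-en-3-one (both C5 epimers)
Conditions: Co2(CO)8 (20 mol%), tetramethylthiourea (60 mol%), CO (1 atm), PhMe, 70 °C
Reagents that add atoms: carbon monoxide, [C-]#[O+]
Why: intramolecular Pauson–Khand reaction, helped by the quaternary propargylic carbon, builds both five-membered rings and the CMe2–C(=O) bond; the C5 configuration formed here does not matter because step 5 erases it.

Step 5
Reactants: 5 (8R)-8-hydroxy-4,4,8-trimethylbicyclo[3.3.0]oct-1-en-3-one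
Product: 7 (6R)-6-hydroxy-2,2,6-trimethylbicyclo[3.3.0]oct-1(5)-en-3-one, via dilithium dienolate 6 (not isolated)
Conditions: LiN(iPr)2 (2.3 equiv), THF–DMPU, −78 °C; then AcOH, −78 °C
Reagents that add atoms: none
Why: kinetic deconjugation: only the ring-fusion γ-hydrogen can be removed (the α′ carbon is quaternary), and α-protonation of the dienolate leaves the alkene in the tetrasubstituted position next to the carbinol.

Step 6
Reactants: 7 (6R)-6-hydroxy-2,2,6-trimethylbicyclo[3.3.0]oct-1(5)-en-3-one
Product: 8 (1R,5R,8R)-8-hydroxy-4,4,8-trimethylbicyclo[3.3.0]octan-3-one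
Conditions: [Ir(cod)(PCy3)(py)]PF6 (5 mol%), H2 (1–4 atm), CH2Cl2, rt
Reagents that add atoms: none
Why: hydroxyl-directed hydrogenation: iridium binds the tertiary allylic OH and delivers H2 to that face, so both ring-fusion hydrogens end up cis to OH (1R,5R), the cis-fused arrangement of the target.

Step 7
Reactants: 8 (1R,5R,8R)-8-hydroxy-4,4,8-trimethylbicyclo[3.3.0]octan-3-one
Product: 10 chloro(methyl)cyclobutanone cycloadduct, via bis-TMS ether 9 (not isolated)
Conditions: TMSOTf (2.4 equiv), Et3N, CH2Cl2, 0 °C; pentane extraction, concentrate; then CH3CHClCOCl (2 equiv), Et3N, hexane, reflux, slow addition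
Reagents that add atoms: trimethylsilyl triflate, C[Si](C)(C)OS(=O)(=O)C(F)(F)F; 2-chloropropanoyl chloride, CC(Cl)C(Cl)=O
Why: the only possible silyl enol ether (the other α carbon is quaternary) undergoes [2+2] cycloaddition with methylchloroketene made in situ, the ketene carbonyl carbon bonding to the nucleophilic CH carbon; the new stereocentres are lost in step 8.

Step 8
Reactants: 10 chloro(methyl)cyclobutanone cycloadduct
Product: 12 (1R,3aR,8aR)-1-hydroxy-1,4,4,6-tetramethyloctahydroazulene-5,7-dione, via dechlorinated cyclobutanone 11 (not isolated)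
Conditions: Zn dust, AcOH, i-PrOH–H2O, 0 °C → rt; then 50 °C
Reagents that add atoms: none
Why: reductive dechlorination, then desilylation and retro-aldol cleavage of the strained four-membered ring (the known two-carbon enlargement of cycloalkanones to 1,3-diones), gives the 2-methyl-1,3-dione without touching C1, C3a or C8a.

Step 9
Reactants: 12 (1R,3aR,8aR)-1-hydroxy-1,4,4,6-tetramethyloctahydroazulene-5,7-dione
Product: 13 (1R,3aR,8aR)-1-hydroxy-7-methoxy-1,4,4,6-tetramethyl-2,3,3a,4,8,8a-hexahydroazulen-5(1H)-one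
Conditions: MeOH, TsOH (2 mol%), 4 Å MS, rt
Reagents that add atoms: methanol, CO
Why: reversible acid-catalysed enol etherification should settle on the less hindered vinylogous ester (OMe away from CMe2, C=O next to CMe2), which is the regioisomer the final transposition needs.

Step 10
Reactants: 2 (2R,3R)-2,3-epoxygeraniol
Product: 14 [(2R,3R)-3-[2-[(2S)-3,3-dimethyloxiran-2-yl]ethyl]-3-methyloxiran-2-yl]methanol
Conditions: ent-Shi ketone (30 mol%), KHSO5 (as 2KHSO5·KHSO4·K2SO4), K2CO3, Bu4NHSO4, MeCN–(MeO)2CH2–aq. buffer (pH 10.5), 0 °C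
Reagents that add atoms: potassium peroxymonosulfate, [K+].[O-]S(=O)(=O)OO
Why: Shi epoxidation (chiral dioxirane, spiro transition state) of the remaining trisubstituted alkene; the enantiomeric ketone gives the (S)-epoxide that becomes the C3 carbinol.

Step 11
Reactants: 14 diepoxy alcohol; 15 2-acetylbutyrolactone
Product: 18 3-[3-[(2R,3R)-3-[2-[(2S)-3,3-dimethyloxiran-2-yl]ethyl]-3-methyloxiran-2-yl]propanoyl]oxolan-2-one, via triflate 16 (not isolated), via dianion 17 (not isolated)
Conditions: 14, Tf2O, 2,6-lutidine, CH2Cl2, −78 °C; separately 15, NaH then n-BuLi, THF, 0 °C; combine at −78 → −40 °C; then AcOH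
Reagents that add atoms: none
Why: Weiler-type dianion alkylation at the terminal carbon by SN2 displacement of the primary triflate at low temperature, faster than any epoxide opening; no stereocentre is affected.

Step 12
Reactants: 18 diepoxy keto lactone
Product: 20 (3′S,5a′R,9a′R)-2′,2′,5a′-trimethyl-3′-(triethylsilyloxy)octahydrospiro[oxolane-3,6′-benzo[b]oxepine]-2,7′-dione, via TES enol ether 19 (not isolated)
Conditions: TESCl (1.1 equiv), Et3N (1.1 equiv), CH2Cl2, 0 °C → rt; filter, concentrate; then TESOTf (0.3 equiv), 2,6-di-tert-butyl-4-methylpyridine (0.5 equiv), CH2Cl2, −78 → −40 °C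
Reagents that add atoms: chlorotriethylsilane, CC[Si](Cl)(CC)CC
Why: Proposed new method: silyl triflate activates the terminal (S)-epoxide, the internal epoxide oxygen attacks its tertiary carbon to give a six-membered epoxonium ion, and the tethered silyl enol ether of the α-acyl-γ-butyrolactone (a 1,3-dicarbonyl π-nucleophile not yet shown in this manifold) opens that ion at its tertiary carbon with inversion through a chair transition state, which forms the oxepane C–O bond, the cyclohexanone C–C bond, the trans ring fusion (5a′R,9a′R) and the spiro carbon while (S)-C3′ is carried over and the silyl group moves from the enol to O3′; the closest known reaction type is the tandem oxa-/carbacyclization of diepoxides ended by silyl enol ethers of methyl ketones.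

Step 13
Reactants: 20 spiro lactone
Product: 21 (3S,5aR,6R,9aR)-2,2,5a-trimethyl-6-[2-(phenylsulfanyl)ethyl]-3-(triethylsilyloxy)octahydrobenzo[b]oxepin-7(2H)-one
Conditions: PhSH (1.5 equiv), K2CO3 (0.3 equiv), DMF, 100 °C
Reagents that add atoms: thiophenol, Sc1ccccc1
Why: thiolate SN2 opening of the lactone at O–CH2 (Krapcho-type) and decarboxylation of the resulting β-keto acid unveil the two-carbon arm, and C6 equilibrates to the equatorial (6R) epimer under the basic conditions.

Step 14
Reactants: 21 sulfide ketone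
Product: 22 (3S,5aR,6R,7S,9aR)-2,2,5a,7-tetramethyl-6-[2-(phenylsulfanyl)ethyl]-3-(triethylsilyloxy)decahydrobenzo[b]oxepin-7-ol
Conditions: MeMgBr (3 equiv), THF, −78 → 0 °C; then aq. NH4Cl
Reagents that add atoms: methylmagnesium bromide, C[Mg]Br
Why: Grignard addition from the equatorial direction, because axial attack is blocked by the syn-axial C5a methyl, gives the axial tertiary alcohol (7S).

Step 15
Reactants: 22 sulfide alcohol; 13 vinylogous ester
Product: 25 target CNP0397160.2, via dilithio reagent 23 (not isolated), via carbinol adduct 24 (not isolated)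
Conditions: 22, n-BuLi (1.05 equiv), THF, −78 °C; lithium 4,4′-di-tert-butylbiphenylide (LiDBB, 2.2 equiv), −78 °C; CeCl3 (1.5 equiv); add 13 pre-treated with LiN(SiMe3)2 (1.0 equiv), −78 → 0 °C; then 1 M HCl, THF, rt
Reagents that add atoms: none
Why: reductive lithiation of the primary phenyl sulfide gives the alkyllithium (used as its organocerium), which adds 1,2 to the hindered carbonyl of the vinylogous ester; acid then hydrolyses the enol ether, eliminates water (Stork–Danheiser transposition) and removes the TES group, and no stereocentre is touched.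

**Compound list**

1 | geraniol, (2E)-3,7-dimethylocta-2,6-dien-1-ol | CC(C)=CCC/C(C)=C/CO | starting material
2 | [(2R,3R)-3-methyl-3-(4-methylpent-3-en-1-yl)oxiran-2-yl]methanol | OC[C@H]1O[C@]1(C)CCC=C(C)C | intermediate
3 | (2S,3R)-2-(chloromethyl)-3-methyl-3-(4-methylpent-3-en-1-yl)oxirane | ClC[C@H]1O[C@]1(C)CCC=C(C)C | intermediate
4 | (3R)-3,7-dimethyloct-6-en-1-yn-3-ol | C#C[C@](C)(O)CCC=C(C)C | intermediate
5 | (8R)-8-hydroxy-4,4,8-trimethylbicyclo[3.3.0]oct-1-en-3-one, C5 epimers | CC1(C)C(=O)C=C2C1CC[C@@]2(C)O | intermediate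
6 | dilithium dienolate of 5 (enolate O–Li and alkoxide O–Li) | CC1(C)C(O[Li])=CC2=C1CC[C@@]2(C)O[Li] | intermediate
7 | (6R)-6-hydroxy-2,2,6-trimethylbicyclo[3.3.0]oct-1(5)-en-3-one | CC1(C)C(=O)CC2=C1CC[C@@]2(C)O | intermediate
8 | (1R,5R,8R)-8-hydroxy-4,4,8-trimethylbicyclo[3.3.0]octan-3-one | CC1(C)[C@@H]2CC[C@@](C)(O)[C@@H]2CC1=O | intermediate
9 | bis-TMS derivative of 8 (TMS enol ether C2=C3, TMS ether at C8) | CC1(C)[C@@H]2CC[C@@](C)(O[Si](C)(C)C)[C@@H]2C=C1O[Si](C)(C)C | intermediate
10 | [2+2] adduct of 9 and methylchloroketene (cyclobutanone fused at C2–C3, C(Cl)Me next to C–OTMS) | CC1(C)[C@@H]2CC[C@@](C)(O[Si](C)(C)C)[C@@H]2C2C(=O)C(C)(Cl)C12O[Si](C)(C)C | intermediate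
11 | dechlorinated cyclobutanone from 10 | CC1(C)[C@@H]2CC[C@@](C)(O[Si](C)(C)C)[C@@H]2C2C(=O)C(C)C12O[Si](C)(C)C | intermediate
12 | (1R,3aR,8aR)-1-hydroxy-1,4,4,6-tetramethyloctahydroazulene-5,7-dione (C6 epimers and enol) | CC1C(=O)C(C)(C)[C@@H]2CC[C@@](C)(O)[C@@H]2CC1=O | intermediate
13 | (1R,3aR,8aR)-1-hydroxy-7-methoxy-1,4,4,6-tetramethyl-2,3,3a,4,8,8a-hexahydroazulen-5(1H)-one | COC1=C(C)C(=O)C(C)(C)[C@@H]2CC[C@@](C)(O)[C@@H]2C1 | intermediate
14 | [(2R,3R)-3-[2-[(2S)-3,3-dimethyloxiran-2-yl]ethyl]-3-methyloxiran-2-yl]methanol | OC[C@H]1O[C@]1(C)CC[C@@H]1OC1(C)C | intermediate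
15 | 3-acetyloxolan-2-one (2-acetylbutyrolactone, racemic) | CC(=O)C1CCOC1=O | starting material
16 | trifluoromethanesulfonate of 14 | O=S(=O)(OC[C@H]1O[C@]1(C)CC[C@@H]1OC1(C)C)C(F)(F)F | intermediate
17 | sodium lithium dianion of 15 | C=C(O[Li])C1=C(O[Na])OCC1 | intermediate
18 | 3-[3-[(2R,3R)-3-[2-[(2S)-3,3-dimethyloxiran-2-yl]ethyl]-3-methyloxiran-2-yl]propanoyl]oxolan-2-one (lactone C3 unassigned) | O=C1OCCC1C(=O)CC[C@H]1O[C@]1(C)CC[C@@H]1OC1(C)C | intermediate
19 | triethylsilyl enol ether of 18 | CC[Si](CC)(CC)OC(CC[C@H]1O[C@]1(C)CC[C@@H]1OC1(C)C)=C1CCOC1=O | intermediate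
20 | (3′S,5a′R,9a′R)-2′,2′,5a′-trimethyl-3′-(triethylsilyloxy)octahydrospiro[oxolane-3,6′-benzo[b]oxepine]-2,7′-dione (spiro carbon unassigned) | O=C1OCCC12[C@@]3(C)CC[C@H](O[Si](CC)(CC)CC)C(C)(C)O[C@@H]3CCC2=O | intermediate
21 | (3S,5aR,6R,9aR)-2,2,5a-trimethyl-6-[2-(phenylsulfanyl)ethyl]-3-(triethylsilyloxy)octahydrobenzo[b]oxepin-7(2H)-one | c1ccccc1SCC[C@@H]1[C@@]2(C)CC[C@H](O[Si](CC)(CC)CC)C(C)(C)O[C@@H]2CCC1=O | intermediate
22 | (3S,5aR,6R,7S,9aR)-2,2,5a,7-tetramethyl-6-[2-(phenylsulfanyl)ethyl]-3-(triethylsilyloxy)decahydrobenzo[b]oxepin-7-ol | c1ccccc1SCC[C@@H]1[C@@]2(C)CC[C@H](O[Si](CC)(CC)CC)C(C)(C)O[C@@H]2CC[C@]1(C)O | intermediate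
23 | O,C-dilithio derivative of 22 (C–SPh replaced by C–Li, O7–Li) | [Li]CC[C@@H]1[C@@]2(C)CC[C@H](O[Si](CC)(CC)CC)C(C)(C)O[C@@H]2CC[C@]1(C)O[Li] | intermediate
24 | 1,2-adduct of 23 to the C5 carbonyl of 13 (shown protonated; new carbinol carbon unassigned) | COC1=C(C)C(O)(CC[C@@H]3[C@@]4(C)CC[C@H](O[Si](CC)(CC)CC)C(C)(C)O[C@@H]4CC[C@]3(C)O)C(C)(C)[C@@H]2CC[C@@](C)(O)[C@@H]2C1 | intermediate
25 | target: 5-[2-[(3S,5aR,6R,7S,9aR)-3,7-dihydroxy-2,2,5a,7-tetramethyldecahydrobenzo[b]oxepin-6-yl]ethyl]-(1R,3aR,8aR)-1-hydroxy-1,4,4,6-tetramethyl-hexahydroazulen-7-one | CC1=C(CC[C@@H]2[C@@]3(C)CC[C@H](O)C(C)(C)O[C@@H]3CC[C@]2(C)O)C(C)(C)[C@@H]2CC[C@@](C)(O)[C@@H]2CC1=O | target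

**Step count**
Total: 15 steps. Longest linear sequence: 10 steps (steps 1–9, then 15). The left branch (steps 1, 10–14, then 15) is 7 steps.

**Three steps most likely to fail**

Step 12 (the proposed new step). The acyl-lactone enol ether is a weaker π-nucleophile than a simple enol silane and may not trap the epoxonium ion.

Step 4 (Pauson–Khand reaction on an alkene with a gem-dimethyl terminus). Insertion of such an alkene is slow and yields can be low. The fallback sets out from 4 and returns at 5; it makes the gem-dimethyl group by enolate alkylation instead. Ozonolysis of the alkene of 4 (O3, CH2Cl2–MeOH, −78 °C, then Me2S; the alkyne reacts much more slowly) gives the hydroxy aldehyde F1, present mainly as its lactol. Wittig methylenation (Ph3P=CH2, THF) gives the terminal enyne F2. Its Pauson–Khand reaction under the step 4 conditions, now with an unhindered monosubstituted alkene, gives the enone F3. Two rounds of LiN(iPr)2/MeI (THF, −78 °C, kinetic cross-conjugated enolate at the α′ carbon) install both methyl groups and return 5.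

Step 7 ([2+2] ring closure onto a carbon flanked by the quaternary CMe2). Methylchloroketene may acylate the enol ether without closing the four-membered ring. The fallback sets out from 9 and returns at 12; it puts in the C6 methyl group separately. Dichloroketene (Cl3CCOCl, zinc–copper couple, Et2O), the most electrophilic ketene, gives the dichlorocyclobutanone F4. Zn/AcOH as in step 8 gives the 6-unsubstituted dione F5. C-Methylation (MeI, K2CO3, acetone) returns 12.

**Further compounds**
F1 | step 4 | (4R)-4-hydroxy-4-methylhex-5-ynal (lactol in equilibrium) | O=CCC[C@@](C)(O)C#C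
F2 | step 4 | (3R)-3-methylhept-6-en-1-yn-3-ol | C#C[C@](C)(O)CCC=C
F3 | step 4 | (8R)-8-hydroxy-8-methylbicyclo[3.3.0]oct-1-en-3-one | O=C1C=C2C(C1)CC[C@@]2(C)O
F4 | step 7 | dichlorocyclobutanone adduct of 9 and dichloroketene | CC1(C)[C@@H]2CC[C@@](C)(O[Si](C)(C)C)[C@@H]2C2C(=O)C(Cl)(Cl)C12O[Si](C)(C)C
F5 | step 7 | (1R,3aR,8aR)-1-hydroxy-1,4,4-trimethyloctahydroazulene-5,7-dione | O=C1CC(=O)C(C)(C)[C@@H]2CC[C@@](C)(O)[C@@H]2C1
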